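**Plan**

- Retrosynthesis: the two aryl–CH2 bonds of ring A (C3'–CH2 and C5'–CH2, i.e. both prenyl groups) are cut first, back to the unprenylated (S)-ketol and dimethylallyl diphosphate. The aryl–acyl bond C1'–C(=O) is cut next, back to a ring-A aryllithium from 4-bromoresorcinol and the N-methoxy-N-methylamide of (S)-3-(4-hydroxyphenyl)lactic acid.
- Forward: no ring is made (rings A and B are bought). The chain is joined by acylation of the aryllithium with the amide, the four benzyl ethers are removed by hydrogenolysis, and both prenyl groups go on last in one enzymatic operation.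
- Feature used: in ring A (the acylresorcinol ring, primed numbers), C3' (ortho to O2' and O4') and C5' (ortho to O4', para to O2') are the only carbons activated by both phenolic oxygens. C6' is meta to both, C1' carries the acyl group and ring B has a single oxygen, so a prenyltransferase has exactly two Friedel–Crafts sites.
- Stereochemistry: the one stereocenter (C2, S) is bought with the hydroxy acid. No bond to it is made or broken, and every later step is chosen so that this α-carbon is not enolised.

Key step: step 8

Assumption: the prenyltransferase is used as a recombinant, purified catalyst whose expression is not counted as a step, and tris(tetrabutylammonium) hydrogen diphosphate is bought.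

**Route**

Step 1
Reactants: 1 (S)-3-(4-hydroxyphenyl)lactic acid [(S)-2-hydroxy-3-(4-hydroxyphenyl)propanoic acid]
Product: 2 benzyl (S)-3-[4-(benzyloxy)phenyl]-2-hydroxypropanoate
Conditions: BnBr (2.2 equiv), K2CO3 (3 equiv), DMF, rt
Reagents that add atoms: benzyl bromide, BrCc1ccccc1
Why: Williamson-type O-alkylation works here because K2CO3 ionises only the carboxylic acid and the phenol, so the benzyl ester and the aryl benzyl ether form while the far less acidic secondary alcohol and the stereocenter next to it stay untouched.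

Step 2
Reactants: 2 benzyl (S)-3-[4-(benzyloxy)phenyl]-2-hydroxypropanoate
Product: 3 benzyl (S)-2-(benzyloxy)-3-[4-(benzyloxy)phenyl]propanoate
Conditions: BnBr (2 equiv), Ag2O (1.5 equiv), CH2Cl2, 4 Å molecular sieves, rt, dark
Reagents that add atoms: benzyl bromide, BrCc1ccccc1
Why: Ag2O-promoted Williamson etherification benzylates the α-hydroxy ester without a free strong base, so the α-carbon, which an alkoxide made with NaH could epimerise, should keep its S configuration.

Step 3
Reactants: 3 benzyl (S)-2-(benzyloxy)-3-[4-(benzyloxy)phenyl]propanoate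
Product: 4 (S)-2-(benzyloxy)-3-[4-(benzyloxy)phenyl]-N-methoxy-N-methylpropanamide
Conditions: MeNHOMe·HCl (2 equiv), i-PrMgCl (4 equiv), THF, −20 to 0 °C
Reagents that add atoms: N,O-dimethylhydroxylamine hydrochloride, CNOC.Cl
Why: Ester aminolysis by the chloromagnesium amide of N,O-dimethylhydroxylamine (Weinreb amide formation) is fast below 0 °C, faster than addition of i-PrMgCl to the ester, and does not deprotonate the α-benzyloxy carbon.

Step 4
Reactants: 5 4-bromoresorcinol (4-bromobenzene-1,3-diol)
Product: 6 2,4-bis(benzyloxy)-1-bromobenzene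
Conditions: BnBr (2.3 equiv), K2CO3 (3 equiv), acetone, reflux
Reagents that add atoms: benzyl bromide, BrCc1ccccc1
Why: Williamson ether synthesis on both phenols gives an aryl bromide whose protecting groups withstand n-BuLi at −78 °C and later leave by hydrogenolysis together with those of 4.

Step 5
Reactants: 6 2,4-bis(benzyloxy)-1-bromobenzene; 4 (S)-2-(benzyloxy)-3-[4-(benzyloxy)phenyl]-N-methoxy-N-methylpropanamide
Product: 9 (S)-2-(benzyloxy)-1-[2,4-bis(benzyloxy)phenyl]-3-[4-(benzyloxy)phenyl]propan-1-one, via aryllithium 7 (not isolated), via tetrahedral lithium adduct 8 (not isolated)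
Conditions: 6 (1.3 equiv), n-BuLi (1.25 equiv), THF, −78 °C; then 4 (1 equiv), −78 to −40 °C; cold 1 M aq. HCl
Reagents that add atoms: none
Why: Bromine–lithium exchange followed by a Weinreb ketone synthesis should give the ketone cleanly because the aryllithium adds once to form the N,O-chelated adduct 8, which collapses only in the acidic quench, and at −78 °C the α-benzyloxy stereocenter is not deprotonated, so S is carried through.

Step 6
Reactants: 9 (S)-2-(benzyloxy)-1-[2,4-bis(benzyloxy)phenyl]-3-[4-(benzyloxy)phenyl]propan-1-one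
Product: 10 (S)-1-(2,4-dihydroxyphenyl)-2-hydroxy-3-(4-hydroxyphenyl)propan-1-one
Conditions: H2 (1 atm), 10% Pd/C, EtOAc–MeOH (1:1), rt
Reagents that add atoms: none
Why: Catalytic hydrogenolysis of benzyl ethers over Pd/C is neutral, so the acid- and base-sensitive α-ketol should keep its configuration, and the electron-rich, hydrogen-bonded 2,4-dihydroxyphenyl ketone is a poor substrate for carbonyl reduction under one atmosphere of H2.

Step 7
Reactants: 11 1-bromo-3-methylbut-2-ene (prenyl bromide)
Product: 12 dimethylallyl diphosphate (3-methylbut-2-en-1-yl diphosphate), triammonium salt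
Conditions: (Bu4N)3HP2O7 (2 equiv), MeCN, rt; Dowex 50WX8 (NH4+ form), 25 mM NH4HCO3; cellulose chromatography; lyophilisation
Reagents that add atoms: tris(tetrabutylammonium) hydrogen diphosphate, CCCC[N+](CCCC)(CCCC)CCCC.CCCC[N+](CCCC)(CCCC)CCCC.CCCC[N+](CCCC)(CCCC)CCCC.OP(=O)([O-])OP(=O)([O-])[O-]; ammonium hydrogencarbonate, [NH4+].OC([O-])=O
Why: SN2 displacement of the primary allylic bromide by the hydrogen diphosphate trianion, made soluble in MeCN by its tetrabutylammonium counter-ions, is the standard way to allylic diphosphates, and cation exchange hands over the water-soluble ammonium salt that the enzyme needs.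

Step 8
Reactants: 10 (S)-1-(2,4-dihydroxyphenyl)-2-hydroxy-3-(4-hydroxyphenyl)propan-1-one; 12 dimethylallyl diphosphate, triammonium salt (two equivalents consumed)
Product: 14 Lespeflorin C6 = (S)-1-[2,4-dihydroxy-3,5-bis(3-methylbut-2-en-1-yl)phenyl]-2-hydroxy-3-(4-hydroxyphenyl)propan-1-one, via 3'-monoprenyl ketol 13 (not isolated)
Conditions: AtaPT (soluble ABBA-fold aromatic prenyltransferase of Aspergillus terreus, recombinant, purified), 12 (3 equiv, in portions), 10 (2 mM), Tris-HCl 50 mM pH 7.5, MgCl2 5 mM, 5% DMSO, 30 °C; EtOAc extraction, chromatography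
Reagents that add atoms: none
Why: The enzyme binds 12 and ionises its C–O bond to diphosphate inside a hydrophobic pocket, giving a dimethylallyl cation/diphosphate ion pair whose primary carbon C1 is attacked by an electron-rich ring-A carbon of the bound acceptor; loss of the ring proton from the arenium ion restores the arene, and the released monoprenyl ketol 13 rebinds for the second transfer. The closest known reaction type is the enzymatic Friedel–Crafts C-prenylation of chalcones, dihydrochalcones and acylphloroglucinols by aromatic prenyltransferases, which includes repeated transfers by promiscuous soluble enzymes. No ring is closed and no stereocenter is formed; the (S)-carbinol carbon is a spectator at pH 7.5 and 30 °C, where the α-ketol should not enolise. The step needs C- over O-alkylation, ring A over ring B, attack at C1 and not C3 of the allyl cation, and two transfers instead of one. The substrate supports this because C3' and C5' are the only carbons activated by both O2' and O4', the 4'-hydroxyl (para to the ketone) is the most acidic phenol and so the one that ionises, the 2'-hydroxyl is held in a hydrogen bond to the carbonyl, and ring B has only one hydroxyl, while the pocket geometry decides normal against reverse attack and the excess of 12 drives the second transfer.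

**Compound list**

1 | (S)-3-(4-hydroxyphenyl)lactic acid | O=C(O)[C@@H](O)Cc1ccc(O)cc1 | starting material
2 | benzyl (S)-3-[4-(benzyloxy)phenyl]-2-hydroxypropanoate | O=C(OCc1ccccc1)[C@@H](O)Cc1ccc(OCc2ccccc2)cc1 | intermediate
3 | benzyl (S)-2-(benzyloxy)-3-[4-(benzyloxy)phenyl]propanoate | O=C(OCc1ccccc1)[C@@H](OCc1ccccc1)Cc1ccc(OCc2ccccc2)cc1 | intermediate
4 | (S)-2-(benzyloxy)-3-[4-(benzyloxy)phenyl]-N-methoxy-N-methylpropanamide | CON(C)C(=O)[C@@H](OCc1ccccc1)Cc1ccc(OCc2ccccc2)cc1 | intermediate
5 | 4-bromoresorcinol | Oc1ccc(Br)c(O)c1 | starting material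
6 | 2,4-bis(benzyloxy)-1-bromobenzene | Brc1ccc(OCc2ccccc2)cc1OCc1ccccc1 | intermediate
7 | [2,4-bis(benzyloxy)phenyl]lithium (not isolated) | [Li]c1ccc(OCc2ccccc2)cc1OCc1ccccc1 | intermediate
8 | lithium (2S)-2-(benzyloxy)-1-[2,4-bis(benzyloxy)phenyl]-3-[4-(benzyloxy)phenyl]-1-[methoxy(methyl)amino]propan-1-olate, C1 configuration undefined (not isolated) | CON(C)C(O[Li])(c1ccc(OCc2ccccc2)cc1OCc1ccccc1)[C@@H](OCc1ccccc1)Cc1ccc(OCc2ccccc2)cc1 | intermediate
9 | (S)-2-(benzyloxy)-1-[2,4-bis(benzyloxy)phenyl]-3-[4-(benzyloxy)phenyl]propan-1-one | O=C(c1ccc(OCc2ccccc2)cc1OCc1ccccc1)[C@@H](OCc1ccccc1)Cc1ccc(OCc2ccccc2)cc1 | intermediate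
10 | (S)-1-(2,4-dihydroxyphenyl)-2-hydroxy-3-(4-hydroxyphenyl)propan-1-one | O=C(c1ccc(O)cc1O)[C@@H](O)Cc1ccc(O)cc1 | intermediate
11 | 1-bromo-3-methylbut-2-ene (prenyl bromide) | CC(C)=CCBr | starting material
12 | dimethylallyl diphosphate, triammonium salt | CC(C)=CCOP(=O)([O-])OP(=O)([O-])[O-].[NH4+].[NH4+].[NH4+] | intermediate
13 | (S)-1-[2,4-dihydroxy-3-(3-methylbut-2-en-1-yl)phenyl]-2-hydroxy-3-(4-hydroxyphenyl)propan-1-one (not isolated) | CC(C)=CCc1c(O)ccc(C(=O)[C@@H](O)Cc2ccc(O)cc2)c1O | intermediate
14 | Lespeflorin C6, (S)-1-[2,4-dihydroxy-3,5-bis(3-methylbut-2-en-1-yl)phenyl]-2-hydroxy-3-(4-hydroxyphenyl)propan-1-one | CC(C)=CCc1cc(C(=O)[C@@H](O)Cc2ccc(O)cc2)c(O)c(CC=C(C)C)c1O | target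

**Step count**

Total step count: 8.
Longest linear sequence: 6 steps (steps 1, 2, 3, 5, 6, 8).

**Steps most likely to fail**

1. Step 8. The acceptor may bind in poses that bring O4', ring B or C3 of the allyl cation to the reacting distance, or the monoprenylated ketol may be released and not taken up again. Transfer would then stop after one prenyl group or go to the wrong atom.
Fallback (sets out from 5, 11 and 1, comes back at 14): the prenyl groups are put on chemically before the aryl–acyl bond is made, at a stage where only the two wanted carbons can react. Compound 5, whose only nucleophilic ring carbons are C2 and C6, is C-alkylated twice with 11 (aq. KOH, 0 °C to rt, phenoxide C-alkylation) to 4-bromo-2,6-bis(3-methylbut-2-en-1-yl)benzene-1,3-diol F1. This is protected (NaH, MOMCl, DMF, 0 °C) as 1-bromo-2,4-bis(methoxymethoxy)-3,5-bis(3-methylbut-2-en-1-yl)benzene F2. Acid 1 is coupled with MeNHOMe·HCl (1-ethyl-3-(3-dimethylaminopropyl)carbodiimide hydrochloride, HOBt, N-methylmorpholine, CH2Cl2) to (S)-2-hydroxy-3-(4-hydroxyphenyl)-N-methoxy-N-methylpropanamide F3. Silylation (TBSCl, imidazole, DMF) gives (S)-2-[(tert-butyldimethylsilyl)oxy]-3-{4-[(tert-butyldimethylsilyl)oxy]phenyl}-N-methoxy-N-methylpropanamide F4. Bromine–lithium exchange of F2 (n-BuLi, THF, −78 °C) gives [2,4-bis(methoxymethoxy)-3,5-bis(3-methylbut-2-en-1-yl)phenyl]lithium F5. F5 adds to F4 and, after a cold 1 M HCl quench, gives (S)-1-[2,4-bis(methoxymethoxy)-3,5-bis(3-methylbut-2-en-1-yl)phenyl]-2-[(tert-butyldimethylsilyl)oxy]-3-{4-[(tert-butyldimethylsilyl)oxy]phenyl}propan-1-one F6. Methanolic HCl (1 M, rt) removes the two methoxymethyl and the two silyl groups and gives 14. Acid-labile groups replace benzyl here because hydrogenolysis would saturate the prenyl groups; the acid must stay dilute and cold enough that the ortho-prenylphenols do not close to chromans.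

2. Step 6. The secondary benzyl ether is cleaved more slowly than the three aryl benzyl ethers, and prolonged exposure to the catalyst may begin to reduce the aryl ketone to the carbinol or the methylene compound.
Fallback (sets out from 9, comes back at 10): reduction is given up and the four ethers are cleaved by a different reaction, Lewis-acid dealkylation with BCl3 and pentamethylbenzene as benzyl-cation scavenger (CH2Cl2, −78 °C, then MeOH/H2O). The ketone is inert to this reagent, and the cold, non-basic medium should not epimerise the α-ketol. No new compound is made on the way.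

3. Step 5. The hindered ortho-alkoxy aryllithium may act as a base toward the α-proton of the amide (amide recovered and partly epimerised), or rearrange on warming before it adds.
Fallback (sets out from 4 and 6, comes back at 9): the acyl substitution is replaced by aldehyde addition and oxidation. Amide 4 is reduced (i-Bu2AlH, THF, −78 °C) to (S)-2-(benzyloxy)-3-[4-(benzyloxy)phenyl]propanal F7. Aryllithium 7 (from 6 and n-BuLi as in step 5) adds to F7 at −78 °C and gives (2S)-2-(benzyloxy)-1-[2,4-bis(benzyloxy)phenyl]-3-[4-(benzyloxy)phenyl]propan-1-ol F8 as a mixture of carbinol epimers. Dess–Martin oxidation (CH2Cl2, rt) removes the new carbinol stereocenter and gives 9.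

**Further compounds**

F1 | step 8 | 4-bromo-2,6-bis(3-methylbut-2-en-1-yl)benzene-1,3-diol | CC(C)=CCc1cc(Br)c(O)c(CC=C(C)C)c1O
F2 | step 8 | 1-bromo-2,4-bis(methoxymethoxy)-3,5-bis(3-methylbut-2-en-1-yl)benzene | CC(C)=CCc1cc(Br)c(OCOC)c(CC=C(C)C)c1OCOC
F3 | step 8 | (S)-2-hydroxy-3-(4-hydroxyphenyl)-N-methoxy-N-methylpropanamide | CON(C)C(=O)[C@@H](O)Cc1ccc(O)cc1
F4 | step 8 | (S)-2-[(tert-butyldimethylsilyl)oxy]-3-{4-[(tert-butyldimethylsilyl)oxy]phenyl}-N-methoxy-N-methylpropanamide | CON(C)C(=O)[C@@H](O[Si](C)(C)C(C)(C)C)Cc1ccc(O[Si](C)(C)C(C)(C)C)cc1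
F5 | step 8 | [2,4-bis(methoxymethoxy)-3,5-bis(3-methylbut-2-en-1-yl)phenyl]lithium | [Li]c1cc(CC=C(C)C)c(OCOC)c(CC=C(C)C)c1OCOC
F6 | step 8 | (S)-1-[2,4-bis(methoxymethoxy)-3,5-bis(3-methylbut-2-en-1-yl)phenyl]-2-[(tert-butyldimethylsilyl)oxy]-3-{4-[(tert-butyldimethylsilyl)oxy]phenyl}propan-1-one | CC(C)=CCc1cc(C(=O)[C@@H](O[Si](C)(C)C(C)(C)C)Cc2ccc(O[Si](C)(C)C(C)(C)C)cc2)c(OCOC)c(CC=C(C)C)c1OCOC
F0 | step 6 | none | none
F7 | step 5 | (S)-2-(benzyloxy)-3-[4-(benzyloxy)phenyl]propanal | O=C[C@@H](OCc1ccccc1)Cc1ccc(OCc2ccccc2)cc1
F8 | step 5 | (2S)-2-(benzyloxy)-1-[2,4-bis(benzyloxy)phenyl]-3-[4-(benzyloxy)phenyl]propan-1-ol, mixture of C1 epimers | OC(c1ccc(OCc2ccccc2)cc1OCc1ccccc1)[C@@H](OCc1ccccc1)Cc1ccc(OCc2ccccc2)cc1
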